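**Retrosynthetic overview**

1. Numbering: ring A is C1 (ketone), C2 (amide carbon), C3 (=CH), C4 (carbinol), C5 and C6 (oxirane carbons, ring B); the trienamide is C7–C13; the aminocyclopentenone is ring C. The route rests on one feature: the amide N on C2 and the oxirane O on C5 stand 1,4 across ring A on the same face, anti to the C4 hydroxyl.
2. Last disconnections: the C4–O silyl ether, then C8–C9 (Stille) between a ring-bound E vinylstannane and the bromodienamide that carries ring C; the stannane comes from a C7≡C8 alkyne.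
3. Core: C2=C3 by dehydrochlorination of the N-chloro amide; ring B by the C5 oxygen closing onto a C6 bromide; both follow N–O cleavage of a 1,2-oxazine bridge.
4. Key disconnection: C2–N and C5–O together, by [4+2] addition of the side-chain acylnitroso compound to the diene C2=C1(OTBS)–C6=C5 of a ring A already stereodefined at C4.
5. Ring order: ring A is bought as a quinone monoketal and desymmetrised at C4 by CuH reduction; then the temporary oxazine ring; then ring B; ring C is made apart and joined last.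

Key step: step 9

Assumption: which enone arm of dienone 6 a given ligand antipode reduces cannot be predicted with confidence; the route is written with whichever antipode of DTBM-SEGPHOS gives the (R)-enone, as settled by the first run.

**Route**

Step 1
Reactants: 1 (triisopropylsilyl)acetylene; 2 4,4-dimethoxycyclohexa-2,5-dien-1-one
Product: 5 4-hydroxy-4-[(triisopropylsilyl)ethynyl]cyclohexa-2,5-dien-1-one, via lithium (triisopropylsilyl)acetylide 3 (not isolated), via quinol ketal carbinol 4 (not isolated)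
Conditions: n-BuLi, THF, −78 °C; then 2, −78 → 0 °C; then 1 M aq. HCl, 0 °C → rt
Reagents that add atoms: water, O
Why: 1,2-addition of the lithium acetylide to the only carbonyl group of the quinone monoketal, then acid hydrolysis of the dimethyl ketal, should give the prochiral p-quinol; no stereocentre is formed.

Step 2
Reactants: 5 4-hydroxy-4-[(triisopropylsilyl)ethynyl]cyclohexa-2,5-dien-1-one
Product: 6 4-[(tert-butyldimethylsilyl)oxy]-4-[(triisopropylsilyl)ethynyl]cyclohexa-2,5-dien-1-one
Conditions: TBSOTf, 2,6-lutidine, CH2Cl2, −78 → 0 °C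
Reagents that add atoms: tert-butyldimethylsilyl triflate, CC(C)(C)[Si](C)(C)OS(=O)(=O)C(F)(F)F
Why: silylation of a tertiary propargylic alcohol with a silyl triflate and a hindered pyridine base is standard; the base keeps the medium non-acidic so the quinol does not rearrange.

Step 3
Reactants: 6 4-[(tert-butyldimethylsilyl)oxy]-4-[(triisopropylsilyl)ethynyl]cyclohexa-2,5-dien-1-one
Product: 7 (R)-4-[(tert-butyldimethylsilyl)oxy]-4-[(triisopropylsilyl)ethynyl]cyclohex-2-en-1-one
Conditions: Cu(OAc)2 (5 mol %), DTBM-SEGPHOS (5.5 mol %, antipode chosen for the (R)-enone), (EtO)2MeSiH (1.05 equiv), t-BuOH (1.1 equiv), toluene, −40 °C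
Reagents that add atoms: none
Why: enantioselective copper hydride conjugate reduction of one of the two enantiotopic enone arms of a 4,4-disubstituted cyclohexadienone (desymmetrisation); the chiral bisphosphine–CuH complex selects the arm and so sets C4 as R, the silyl-capped alkyne is inert to CuH, and one equivalent of silane with t-BuOH turnover limits reduction of the second arm.

Step 4
Reactants: 7 (R)-4-[(tert-butyldimethylsilyl)oxy]-4-[(triisopropylsilyl)ethynyl]cyclohex-2-en-1-one
Product: 8 (R)-2,5-bis[(tert-butyldimethylsilyl)oxy]-5-[(triisopropylsilyl)ethynyl]cyclohexa-1,3-diene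
Conditions: TBSOTf, Et3N, CH2Cl2, 0 °C; aq. NaHCO3 work-up, Et3N-deactivated silica, used at once
Reagents that add atoms: tert-butyldimethylsilyl triflate, CC(C)(C)[Si](C)(C)OS(=O)(=O)C(F)(F)F
Why: soft enolisation (O-silylation, then deprotonation by the amine) can only occur at the α′ carbon C2 because C4 is quaternary, so the cross-conjugated 2-silyloxy diene should form alone; C4 is untouched, and base-buffered handling avoids acid-induced loss of silanol to the arene.

Step 5
Reactants: 9 (S)-3-bromo-2-methylpropan-1-ol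
Product: 10 (R)-2-methylhexan-1-ol
Conditions: n-PrMgBr (2.5 equiv), Li2CuCl4 (3 mol %), THF, −20 → 0 °C; aq. NH4Cl
Reagents that add atoms: n-propylmagnesium bromide, CCC[Mg]Br
Why: copper-catalysed alkyl–alkyl cross-coupling of a primary bromide with a Grignard reagent (Kochi type), the first equivalent of Grignard masking the alcohol as its magnesium alkoxide; the stereocentre is not at the reacting carbon and is carried through, the descriptor changing from S to R only because the CIP ranking changes.

Step 6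
Reactants: 10 (R)-2-methylhexan-1-ol
Product: 12 ethyl (R,E)-4-methyloct-2-enoate, via (R)-2-methylhexanal 11 (not isolated)
Conditions: IBX, Ph3P=CHCO2Et, DMSO, rt
Reagents that add atoms: (ethoxycarbonylmethylene)triphenylphosphorane, CCOC(=O)C=P(c1ccccc1)(c1ccccc1)c1ccccc1
Why: tandem oxidation–Wittig reaction, in which the stabilised ylide traps the aldehyde as it forms and gives the E enoate, so the epimerisable α-branched aldehyde has no lifetime in the flask.

Step 7
Reactants: 12 ethyl (R,E)-4-methyloct-2-enoate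
Product: 13 (R,E)-4-methyloct-2-enoic acid
Conditions: LiOH, THF/MeOH/H2O, rt; then 1 M aq. HCl
Reagents that add atoms: lithium hydroxide, [Li+].[OH-]
Why: ester saponification; the γ-hydrogen is not acidic enough under LiOH at room temperature for the stereocentre or the alkene position to be disturbed.

Step 8
Reactants: 13 (R,E)-4-methyloct-2-enoic acid
Product: 15 (R,E)-N-hydroxy-4-methyloct-2-enamide, via acyl imidazolide 14 (not isolated)
Conditions: CDI, THF, rt; then NH2OH·HCl, rt
Reagents that add atoms: hydroxylamine hydrochloride, [NH3+]O.[Cl-]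
Why: activation of the acid as its acyl imidazolide and N-acylation of hydroxylamine should give the hydroxamic acid while avoiding the conjugate addition that free hydroxylamine can undergo with the enoate.

Step 9
Reactants: 8 (R)-2,5-bis[(tert-butyldimethylsilyl)oxy]-5-[(triisopropylsilyl)ethynyl]cyclohexa-1,3-diene; 15 (R,E)-N-hydroxy-4-methyloct-2-enamide
Product: 17 (R,E)-1-{(1R,4R,7S)-5,7-bis[(tert-butyldimethylsilyl)oxy]-7-[(triisopropylsilyl)ethynyl]-2-oxa-3-azabicyclo[2.2.2]oct-5-en-3-yl}-4-methyloct-2-en-1-one, via acylnitroso dienophile 16 (not isolated)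
Conditions: Bu4NIO4 (1.3 equiv), CH2Cl2, −20 → 0 °C, 15 (1.3 equiv) added slowly to 8 and the oxidant
Reagents that add atoms: none
Why: Bu4NIO4 oxidises 15 to the acylnitroso compound 16, which is trapped at once by the s-cis-locked diene in a concerted but asynchronous hetero-Diels–Alder reaction, the known acylnitroso cycloaddition of cyclohexa-1,3-dienes and 2-silyloxydienes. The 1,2-oxazine ring is closed as a [4+2] bridge, suprafacial on both partners, across C2 and C5 of ring A, forming C2–N and C5–O in one event. The two new bridgehead stereocentres (C2 and C5) are cis to each other by the suprafacial addition and are set relative to C4 by the face of attack, which should be anti to the bulky C4 silyl ether and over the slim alkynyl rod. The step needs N to bond to C2 and O to C5, and the substrate secures this twice: C2 is the nucleophilic terminus of the silyl enol ether and pairs with the electrophilic nitrogen, and the N-acyl end avoids the terminus next to the quaternary C4. Slow addition keeps 16 dilute so that its dimerisation and the nitroso-ene path do not compete with the cyclic diene. The whole acyl chain arrives on nitrogen, the C5 oxygen later becomes the oxirane oxygen, and the surviving enol ether marks C6 for bromination.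

Step 10
Reactants: 17 the N-acyl oxazine adduct of step 9
Product: 18 (R,E)-N-{(1R,4R,5S)-2,5-bis[(tert-butyldimethylsilyl)oxy]-4-hydroxy-5-[(triisopropylsilyl)ethynyl]cyclohex-2-en-1-yl}-4-methyloct-2-enamide
Conditions: SmI2 (2.5 equiv), THF, −78 °C; aq. NaHCO3; crude product taken on directly
Reagents that add atoms: none
Why: reductive N–O cleavage of an N-acyl 1,2-oxazine by single-electron transfer from SmI2 proceeds at low temperature under anhydrous, non-acidic conditions, so the silyl enol ether, the silyl alkyne and the conjugated amide should survive; no stereocentre is touched.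

Step 11
Reactants: 18 the C5-hydroxy silyl enol ether of step 10
Product: 20 (R,E)-N-{(1S,3R,5S,6R)-5-[(tert-butyldimethylsilyl)oxy]-2-oxo-5-[(triisopropylsilyl)ethynyl]-7-oxabicyclo[4.1.0]heptan-3-yl}-4-methyloct-2-enamide, via α-bromo ketone 19 (not isolated)
Conditions: NBS, THF, −78 °C; then Et3N, −78 °C → rt
Reagents that add atoms: none
Why: electrophilic bromination of the silyl enol ether at C6 gives the α-bromo ketone, and the C5 oxygen then displaces bromide in an intramolecular SN2 halohydrin-to-epoxide closure with inversion at C6; the oxirane can only be cis-fused, so its face is fixed by the C5 oxygen set in step 9, and any bromide delivered cis to the hydroxyl should epimerise through the enol under the amine before it closes.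

Step 12
Reactants: 20 the saturated α-amido epoxy ketone of step 11
Product: 23 (R,E)-N-{(1S,5S,6R)-5-[(tert-butyldimethylsilyl)oxy]-2-oxo-5-[(triisopropylsilyl)ethynyl]-7-oxabicyclo[4.1.0]hept-3-en-3-yl}-4-methyloct-2-enamide, via N-chloro amide 21 (not isolated), via N-acyl imine 22 (not isolated)
Conditions: t-BuOCl (1.1 equiv), CH2Cl2, −20 °C, dark; then DABCO, −20 → 0 °C
Reagents that add atoms: none
Why: N-chlorination of the secondary amide and base-induced dehydrochlorination (the sequence used for dehydroamino acid derivatives) removes the acidic C2–H to give the N-acyl imine, which tautomerises into conjugation with the C1 ketone as the hydrogen-bonded 2-amidoenone; C2 is the only enolisable position, and its stereocentre is cleared here.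

Step 13
Reactants: 23 the silyl-alkynyl epoxy amidoenone of step 12
Product: 24 (R,E)-N-{(1S,5S,6R)-5-[(tert-butyldimethylsilyl)oxy]-5-ethynyl-2-oxo-7-oxabicyclo[4.1.0]hept-3-en-3-yl}-4-methyloct-2-enamide
Conditions: TBAF, AcOH (1:1), THF, 0 °C → rt
Reagents that add atoms: none
Why: fluoride cleaves the C(sp)–Si bond much faster than the hindered tertiary Si–O bond, and the acetic acid buffer protects the epoxy enone; the tertiary silyl ether is kept on purpose, because a free C4 alkoxide anti to the oxirane would invite Payne rearrangement.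

Step 14
Reactants: 24 the terminal alkyne of step 13
Product: 25 (R,E)-N-{(1S,5S,6R)-5-[(tert-butyldimethylsilyl)oxy]-2-oxo-5-[(E)-2-(tributylstannyl)vinyl]-7-oxabicyclo[4.1.0]hept-3-en-3-yl}-4-methyloct-2-enamide
Conditions: Bu3SnH, Pd(PPh3)2Cl2 (cat.), THF, 0 °C
Reagents that add atoms: tributyltin hydride, CCCC[SnH](CCCC)CCCC
Why: palladium-catalysed syn hydrostannation of a terminal alkyne places tin on the terminal carbon C8, away from the quaternary C4, and gives the E vinylstannane; under acid-free conditions the alkyne should react much faster than the hindered, amide-substituted enone.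

Step 15
Reactants: 26 pyridine–sulfur trioxide complex (pyridinium-1-sulfonate)
Product: 27 potassium (1E,3E)-5-oxopenta-1,3-dien-1-olate (glutaconaldehyde potassium salt)
Conditions: KOH, H2O, −20 → 40 °C
Reagents that add atoms: potassium hydroxide, [K+].[OH-]
Why: hydroxide opens the N-sulfonated pyridinium ring (Zincke-type ring opening) and hydrolysis of the resulting sulfamate imine gives the all-trans enolate.

Step 16
Reactants: 27 glutaconaldehyde potassium salt
Product: 28 (2E,4E)-5-bromopenta-2,4-dienal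
Conditions: PPh3, Br2, CH2Cl2, 0 °C; then 27, 0 °C → rt
Reagents that add atoms: bromine, BrBr
Why: the enolate oxygen is activated by Ph3PBr2 as an oxyphosphonium salt and bromide replaces it by addition–elimination at the terminal carbon with loss of Ph3PO (vinylogous deoxybromination), giving the thermodynamically favoured E,E dienal.

Step 17
Reactants: 28 (2E,4E)-5-bromopenta-2,4-dienal
Product: 29 (2E,4E)-5-bromopenta-2,4-dienoic acid
Conditions: NaClO2, NaH2PO4, 2-methylbut-2-ene, t-BuOH/H2O, rt
Reagents that add atoms: sodium chlorite, [Na+].[O-]Cl=O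
Why: Pinnick oxidation converts the enal into the acid without touching the diene or the vinyl bromide, the alkene additive scavenging hypochlorous acid.

Step 18
Reactants: 30 cyclopentane-1,3-dione
Product: 31 2-(hydroxyimino)cyclopentane-1,3-dione
Conditions: NaNO2, aq. HCl, 0 °C
Reagents that add atoms: sodium nitrite, [Na+].[O-]N=O
Why: nitrosation of the doubly activated C2 methylene by nitrous acid, then tautomerisation, gives the 2-oxime.

Step 19
Reactants: 31 2-(hydroxyimino)cyclopentane-1,3-dione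
Product: 32 2-amino-3-hydroxycyclopent-2-en-1-one hydrochloride
Conditions: H2 (1 atm), Pd/C, HCl, MeOH, rt
Reagents that add atoms: hydrogen chloride, Cl
Why: catalytic hydrogenation of the oxime in acidic methanol gives the amine, which is isolated as the stable hydrochloride of its enol form so that it cannot self-condense.

Step 20
Reactants: 29 (2E,4E)-5-bromopenta-2,4-dienoic acid; 32 2-amino-3-hydroxycyclopent-2-en-1-one hydrochloride
Product: 34 (2E,4E)-5-bromo-N-(2-hydroxy-5-oxocyclopent-1-en-1-yl)penta-2,4-dienamide, via dienoyl chloride 33 (not isolated)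
Conditions: (COCl)2, DMF (cat.), CH2Cl2, 0 °C → rt, evaporate; then 32, Et3N, THF, 0 °C → rt
Reagents that add atoms: none
Why: acid chloride formation and N-acylation of the liberated amine; the amino group should be more nucleophilic than the vinylogous-acid hydroxyl, and an O-acyl isomer would pass its acyl group on to nitrogen.

Step 21
Reactants: 25 the E vinylstannane of step 14; 34 (2E,4E)-5-bromo-N-(2-hydroxy-5-oxocyclopent-1-en-1-yl)penta-2,4-dienamide
Product: 35 (R,E)-N-{(1S,5R,6R)-5-[(tert-butyldimethylsilyl)oxy]-5-[(1E,3E,5E)-7-[(2-hydroxy-5-oxocyclopent-1-en-1-yl)amino]-7-oxohepta-1,3,5-trien-1-yl]-2-oxo-7-oxabicyclo[4.1.0]hept-3-en-3-yl}-4-methyloct-2-enamide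
Conditions: Pd(MeCN)2Cl2 (5 mol %), DMF, rt, dark
Reagents that add atoms: none
Why: Stille cross-coupling of a vinylstannane with an activated vinyl bromide under ligand-free conditions forms C8–C9 at room temperature with retention of both alkene geometries and should tolerate the free enol and the epoxy enone.

Step 22
Reactants: 35 the C4 silyl ether of the target
Product: 36 (R,E)-N-{(1S,5R,6R)-5-hydroxy-5-[(1E,3E,5E)-7-[(2-hydroxy-5-oxocyclopent-1-en-1-yl)amino]-7-oxohepta-1,3,5-trien-1-yl]-2-oxo-7-oxabicyclo[4.1.0]hept-3-en-3-yl}-4-methyloct-2-enamide (CNP0259807.5)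
Conditions: HF·pyridine, pyridine, THF, 0 °C → rt
Reagents that add atoms: none
Why: buffered acidic fluoride cleaves the tertiary silyl ether without ever forming the C4 alkoxide, so the anti epoxy alcohol cannot undergo Payne rearrangement and the trienamide and epoxy enone should be left intact.

**Compound list**

1 | (triisopropylsilyl)acetylene | C#C[Si](C(C)C)(C(C)C)C(C)C | starting material
2 | 4,4-dimethoxycyclohexa-2,5-dien-1-one | COC1(OC)C=CC(=O)C=C1 | starting material
3 | lithium (triisopropylsilyl)acetylide | [Li]C#C[Si](C(C)C)(C(C)C)C(C)C | intermediate (not isolated)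
4 | 4,4-dimethoxy-1-[(triisopropylsilyl)ethynyl]cyclohexa-2,5-dien-1-ol | COC1(OC)C=CC(O)(C#C[Si](C(C)C)(C(C)C)C(C)C)C=C1 | intermediate (not isolated)
5 | 4-hydroxy-4-[(triisopropylsilyl)ethynyl]cyclohexa-2,5-dien-1-one | O=C1C=CC(O)(C#C[Si](C(C)C)(C(C)C)C(C)C)C=C1 | intermediate
6 | 4-[(tert-butyldimethylsilyl)oxy]-4-[(triisopropylsilyl)ethynyl]cyclohexa-2,5-dien-1-one | O=C1C=CC(O[Si](C)(C)C(C)(C)C)(C#C[Si](C(C)C)(C(C)C)C(C)C)C=C1 | intermediate
7 | (R)-4-[(tert-butyldimethylsilyl)oxy]-4-[(triisopropylsilyl)ethynyl]cyclohex-2-en-1-one | O=C1C=C[C@@](O[Si](C)(C)C(C)(C)C)(C#C[Si](C(C)C)(C(C)C)C(C)C)CC1 | intermediate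
8 | (R)-2,5-bis[(tert-butyldimethylsilyl)oxy]-5-[(triisopropylsilyl)ethynyl]cyclohexa-1,3-diene | C1=C(O[Si](C)(C)C(C)(C)C)C=C[C@@](O[Si](C)(C)C(C)(C)C)(C#C[Si](C(C)C)(C(C)C)C(C)C)C1 | intermediate
9 | (S)-3-bromo-2-methylpropan-1-ol | BrC[C@@H](C)CO | starting material
10 | (R)-2-methylhexan-1-ol | CCCC[C@@H](C)CO | intermediate
11 | (R)-2-methylhexanal | CCCC[C@@H](C)C=O | intermediate (not isolated)
12 | ethyl (R,E)-4-methyloct-2-enoate | CCCC[C@@H](C)/C=C/C(=O)OCC | intermediate
13 | (R,E)-4-methyloct-2-enoic acid | CCCC[C@@H](C)/C=C/C(=O)O | intermediate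
14 | (R,E)-1-(1H-imidazol-1-yl)-4-methyloct-2-en-1-one | CCCC[C@@H](C)/C=C/C(=O)n1ccnc1 | intermediate (not isolated)
15 | (R,E)-N-hydroxy-4-methyloct-2-enamide | CCCC[C@@H](C)/C=C/C(=O)NO | intermediate
16 | (R,E)-4-methyl-1-nitrosooct-2-en-1-one | CCCC[C@@H](C)/C=C/C(=O)N=O | intermediate (not isolated)
17 | (R,E)-1-{(1R,4R,7S)-5,7-bis[(tert-butyldimethylsilyl)oxy]-7-[(triisopropylsilyl)ethynyl]-2-oxa-3-azabicyclo[2.2.2]oct-5-en-3-yl}-4-methyloct-2-en-1-one | CCCC[C@@H](C)/C=C/C(=O)N1O[C@@H]2C=C(O[Si](C)(C)C(C)(C)C)[C@H]1C[C@]2(O[Si](C)(C)C(C)(C)C)C#C[Si](C(C)C)(C(C)C)C(C)C | intermediate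
18 | (R,E)-N-{(1R,4R,5S)-2,5-bis[(tert-butyldimethylsilyl)oxy]-4-hydroxy-5-[(triisopropylsilyl)ethynyl]cyclohex-2-en-1-yl}-4-methyloct-2-enamide | CCCC[C@@H](C)/C=C/C(=O)N[C@@H]1C[C@](O[Si](C)(C)C(C)(C)C)(C#C[Si](C(C)C)(C(C)C)C(C)C)[C@H](O)C=C1O[Si](C)(C)C(C)(C)C | intermediate
19 | (R,E)-N-{(1R,3R,4S,5S)-3-bromo-5-[(tert-butyldimethylsilyl)oxy]-4-hydroxy-2-oxo-5-[(triisopropylsilyl)ethynyl]cyclohexyl}-4-methyloct-2-enamide | CCCC[C@@H](C)/C=C/C(=O)N[C@@H]1C[C@](O[Si](C)(C)C(C)(C)C)(C#C[Si](C(C)C)(C(C)C)C(C)C)[C@H](O)[C@@H](Br)C1=O | intermediate (not isolated)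
20 | (R,E)-N-{(1S,3R,5S,6R)-5-[(tert-butyldimethylsilyl)oxy]-2-oxo-5-[(triisopropylsilyl)ethynyl]-7-oxabicyclo[4.1.0]heptan-3-yl}-4-methyloct-2-enamide | CCCC[C@@H](C)/C=C/C(=O)N[C@@H]1C[C@](O[Si](C)(C)C(C)(C)C)(C#C[Si](C(C)C)(C(C)C)C(C)C)[C@@H]2O[C@@H]2C1=O | intermediate
21 | (R,E)-N-chloro-N-{(1S,3R,5S,6R)-5-[(tert-butyldimethylsilyl)oxy]-2-oxo-5-[(triisopropylsilyl)ethynyl]-7-oxabicyclo[4.1.0]heptan-3-yl}-4-methyloct-2-enamide | CCCC[C@@H](C)/C=C/C(=O)N(Cl)[C@@H]1C[C@](O[Si](C)(C)C(C)(C)C)(C#C[Si](C(C)C)(C(C)C)C(C)C)[C@@H]2O[C@@H]2C1=O | intermediate (not isolated)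
22 | (R,E)-N-{(1S,5S,6R)-5-[(tert-butyldimethylsilyl)oxy]-2-oxo-5-[(triisopropylsilyl)ethynyl]-7-oxabicyclo[4.1.0]heptan-3-ylidene}-4-methyloct-2-enamide | CCCC[C@@H](C)/C=C/C(=O)N=C1C[C@](O[Si](C)(C)C(C)(C)C)(C#C[Si](C(C)C)(C(C)C)C(C)C)[C@@H]2O[C@@H]2C1=O | intermediate (not isolated)
23 | (R,E)-N-{(1S,5S,6R)-5-[(tert-butyldimethylsilyl)oxy]-2-oxo-5-[(triisopropylsilyl)ethynyl]-7-oxabicyclo[4.1.0]hept-3-en-3-yl}-4-methyloct-2-enamide | CCCC[C@@H](C)/C=C/C(=O)NC1=C[C@](O[Si](C)(C)C(C)(C)C)(C#C[Si](C(C)C)(C(C)C)C(C)C)[C@@H]2O[C@@H]2C1=O | intermediate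
24 | (R,E)-N-{(1S,5S,6R)-5-[(tert-butyldimethylsilyl)oxy]-5-ethynyl-2-oxo-7-oxabicyclo[4.1.0]hept-3-en-3-yl}-4-methyloct-2-enamide | CCCC[C@@H](C)/C=C/C(=O)NC1=C[C@](O[Si](C)(C)C(C)(C)C)(C#C)[C@@H]2O[C@@H]2C1=O | intermediate
25 | (R,E)-N-{(1S,5S,6R)-5-[(tert-butyldimethylsilyl)oxy]-2-oxo-5-[(E)-2-(tributylstannyl)vinyl]-7-oxabicyclo[4.1.0]hept-3-en-3-yl}-4-methyloct-2-enamide | CCCC[C@@H](C)/C=C/C(=O)NC1=C[C@](O[Si](C)(C)C(C)(C)C)(/C=C/[Sn](CCCC)(CCCC)CCCC)[C@@H]2O[C@@H]2C1=O | intermediate
26 | pyridine–sulfur trioxide complex (pyridinium-1-sulfonate) | [O-]S(=O)(=O)[n+]1ccccc1 | starting material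
27 | potassium (1E,3E)-5-oxopenta-1,3-dien-1-olate | [K+].[O-]/C=C/C=C/C=O | intermediate
28 | (2E,4E)-5-bromopenta-2,4-dienal | Br/C=C/C=C/C=O | intermediate
29 | (2E,4E)-5-bromopenta-2,4-dienoic acid | Br/C=C/C=C/C(=O)O | intermediate
30 | cyclopentane-1,3-dione | O=C1CCC(=O)C1 | starting material
31 | 2-(hydroxyimino)cyclopentane-1,3-dione | ON=C1C(=O)CCC1=O | intermediate
32 | 2-amino-3-hydroxycyclopent-2-en-1-one hydrochloride | [NH3+]C1=C(O)CCC1=O.[Cl-] | intermediate
33 | (2E,4E)-5-bromopenta-2,4-dienoyl chloride | Br/C=C/C=C/C(=O)Cl | intermediate (not isolated)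
34 | (2E,4E)-5-bromo-N-(2-hydroxy-5-oxocyclopent-1-en-1-yl)penta-2,4-dienamide | Br/C=C/C=C/C(=O)NC1=C(O)CCC1=O | intermediate
35 | (R,E)-N-{(1S,5R,6R)-5-[(tert-butyldimethylsilyl)oxy]-5-[(1E,3E,5E)-7-[(2-hydroxy-5-oxocyclopent-1-en-1-yl)amino]-7-oxohepta-1,3,5-trien-1-yl]-2-oxo-7-oxabicyclo[4.1.0]hept-3-en-3-yl}-4-methyloct-2-enamide | CCCC[C@@H](C)/C=C/C(=O)NC1=C[C@](O[Si](C)(C)C(C)(C)C)(/C=C/C=C/C=C/C(=O)NC2=C(O)CCC2=O)[C@@H]2O[C@@H]2C1=O | intermediate
36 | (R,E)-N-{(1S,5R,6R)-5-hydroxy-5-[(1E,3E,5E)-7-[(2-hydroxy-5-oxocyclopent-1-en-1-yl)amino]-7-oxohepta-1,3,5-trien-1-yl]-2-oxo-7-oxabicyclo[4.1.0]hept-3-en-3-yl}-4-methyloct-2-enamide | CCCC[C@@H](C)/C=C/C(=O)NC1=C[C@](O)(/C=C/C=C/C=C/C(=O)NC2=C(O)CCC2=O)[C@@H]2O[C@@H]2C1=O | target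

**Step count**

Total step count: 22.
Longest linear sequence: 12 steps (steps 1–4, 9–14, 21 and 22).

**Steps most likely to fail**

Step 9. The cycloaddition may fail through poor facial discrimination at C5 (approach syn to the silyl ether), or through open-chain capture of the enol ether carbon by nitrogen without closure of the C5–O bond. The fallback sets out from 7 and comes back to the route at 23; it introduces the C5 oxygen and the C2 nitrogen one after the other. Weitz–Scheffer epoxidation of 7 (t-BuOOH, DBU, CH2Cl2, 0 °C) should add the peroxide to C5 anti to the silyloxy group and give the epoxy ketone (1S,5S,6R)-5-[(tert-butyldimethylsilyl)oxy]-5-[(triisopropylsilyl)ethynyl]-7-oxabicyclo[4.1.0]heptan-2-one F1. Its potassium enolate (KHMDS, THF, −78 °C), which can form only towards C2, takes an azide group from 2,4,6-triisopropylbenzenesulfonyl azide (AcOH quench) to give the α-azido ketone (1S,5S,6R)-3-azido-5-[(tert-butyldimethylsilyl)oxy]-5-[(triisopropylsilyl)ethynyl]-7-oxabicyclo[4.1.0]heptan-2-one F2, whose C3 epimers need no separation. Staudinger reduction with PMe3 in wet THF in the presence of the acyl imidazolide 14 gives the amide (R,E)-N-{(1S,5S,6R)-5-[(tert-butyldimethylsilyl)oxy]-2-oxo-5-[(triisopropylsilyl)ethynyl]-7-oxabicyclo[4.1.0]heptan-3-yl}-4-methyloct-2-enamide as its C3 epimer mixture F3, and the conditions of step 12 take both epimers to 23.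

Step 3. The catalyst may fail to tell the two enantiotopic enone arms apart, or reduction may run on into the second arm. The fallback sets out from 6 and comes back at 7; it makes the over-reduction the plan and moves the desymmetrisation to an enolisation. Both alkenes of 6 are reduced with achiral copper hydride ([(Ph3P)CuH]6 cat., excess (EtO)2MeSiH, t-BuOH, toluene, rt) to the achiral ketone 4-[(tert-butyldimethylsilyl)oxy]-4-[(triisopropylsilyl)ethynyl]cyclohexan-1-one F4. Enantioselective deprotonation with C2-symmetric lithium bis(1-phenylethyl)amide and LiCl with TMSCl as internal quench (THF, −100 °C; base antipode chosen as for the ligand) gives the silyl enol ether (R)-tert-butyldimethyl{[1-[(triisopropylsilyl)ethynyl]-4-[(trimethylsilyl)oxy]cyclohex-3-en-1-yl]oxy}silane F5, and Saegusa–Ito oxidation (Pd(OAc)2, MeCN, rt) gives 7.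

Step 12. Chlorine may be transferred to sites other than the amide nitrogen, or the base may open the epoxy ketone before hydrogen chloride is lost. The fallback sets out from 20 and comes back at 23; it installs the alkene by selenoxide elimination. The dianion of 20 (LiHMDS, 2.2 equiv, THF, −78 °C) is selenenylated at C2 with PhSeCl to give the selenide (R,E)-N-{(1S,5S,6R)-5-[(tert-butyldimethylsilyl)oxy]-2-oxo-3-(phenylselanyl)-5-[(triisopropylsilyl)ethynyl]-7-oxabicyclo[4.1.0]heptan-3-yl}-4-methyloct-2-enamide F6, and oxidation (H2O2, pyridine, CH2Cl2, 0 °C) triggers syn-elimination across C2–C3 to give 23.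

**Further compounds**

F1 | step 9 | (1S,5S,6R)-5-[(tert-butyldimethylsilyl)oxy]-5-[(triisopropylsilyl)ethynyl]-7-oxabicyclo[4.1.0]heptan-2-one | C1C[C@](O[Si](C)(C)C(C)(C)C)(C#C[Si](C(C)C)(C(C)C)C(C)C)[C@@H]2O[C@@H]2C1=O
F2 | step 9 | (1S,5S,6R)-3-azido-5-[(tert-butyldimethylsilyl)oxy]-5-[(triisopropylsilyl)ethynyl]-7-oxabicyclo[4.1.0]heptan-2-one (C3 epimers) | [N-]=[N+]=NC1C[C@](O[Si](C)(C)C(C)(C)C)(C#C[Si](C(C)C)(C(C)C)C(C)C)[C@@H]2O[C@@H]2C1=O
F3 | step 9 | (R,E)-N-{(1S,5S,6R)-5-[(tert-butyldimethylsilyl)oxy]-2-oxo-5-[(triisopropylsilyl)ethynyl]-7-oxabicyclo[4.1.0]heptan-3-yl}-4-methyloct-2-enamide (C3 epimers) | CCCC[C@@H](C)/C=C/C(=O)NC1C[C@](O[Si](C)(C)C(C)(C)C)(C#C[Si](C(C)C)(C(C)C)C(C)C)[C@@H]2O[C@@H]2C1=O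
F4 | step 3 | 4-[(tert-butyldimethylsilyl)oxy]-4-[(triisopropylsilyl)ethynyl]cyclohexan-1-one | O=C1CCC(O[Si](C)(C)C(C)(C)C)(C#C[Si](C(C)C)(C(C)C)C(C)C)CC1
F5 | step 3 | (R)-tert-butyldimethyl{[1-[(triisopropylsilyl)ethynyl]-4-[(trimethylsilyl)oxy]cyclohex-3-en-1-yl]oxy}silane | C[Si](C)(C)OC1=CC[C@@](O[Si](C)(C)C(C)(C)C)(C#C[Si](C(C)C)(C(C)C)C(C)C)CC1
F6 | step 12 | (R,E)-N-{(1S,5S,6R)-5-[(tert-butyldimethylsilyl)oxy]-2-oxo-3-(phenylselanyl)-5-[(triisopropylsilyl)ethynyl]-7-oxabicyclo[4.1.0]heptan-3-yl}-4-methyloct-2-enamide (C3 epimers) | CCCC[C@@H](C)/C=C/C(=O)NC1([Se]c2ccccc2)C[C@](O[Si](C)(C)C(C)(C)C)(C#C[Si](C(C)C)(C(C)C)C(C)C)[C@@H]2O[C@@H]2C1=O
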